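**Retrosynthetic overview**

- The strategy rests on the C3–C4 bond of the pyran ring (ring C) of the upper flavan, the unit whose ring B is bonded through C6' to C8 of the lower catechin. C4 is the benzylic CH2 on ring A and C3 is the carbinol carbon next to C2, so a C3=C4 alkene can be closed by metathesis and then take up the C3 hydroxyl trans to the C2 aryl group.
- Target 20 ⇐ hydrogenolysis of nine benzyl ethers (19) ⇐ anti hydroboration–oxidation of flav-3-ene 17 ⇐ ring-closing metathesis of diene 16.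
- 16 ⇐ Wittig methylenation of aldehyde 15 ⇐ iridium-catalysed branched allylic etherification of cinnamyl carbonate 11 with salicylaldehyde 13, which sets the upper C2.
- 11 ⇐ cinnamate 9 ⇐ Suzuki–Miyaura coupling (C6'–C8 biaryl bond) of 8-bromo-penta-O-benzylcatechin 4 with cinnamate boronate 8.
- Ring order: the three lower rings come intact from (+)-catechin, upper ring B from 3,4-bis(benzyloxy)benzaldehyde and upper ring A from 2,4,6-trihydroxybenzaldehyde; upper ring C is the only ring built, last, in step 13.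

Key step: step 13

Remark: the C6'–C8 biaryl axis carries three ortho substituents and the target defines no axial configuration, so the axis is taken as not configurationally fixed; intermediates may appear as rotamer mixtures.

Remark: the sense of induction in step 11 is assigned by analogy with simple cinnamyl carbonates; should the (R)-ether form instead, the antipodal ligand would be used.

Naming note: "penta-O-benzylcatechin-8-yl" stands for (2R,3S)-3,5,7-tris(benzyloxy)-2-[3,4-bis(benzyloxy)phenyl]chroman-8-yl.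

**Route**

Step 1
Reactants: 1 (+)-catechin
Product: 2 (2R,3S)-5,7,3',4'-tetra-O-benzylcatechin
Conditions: BnBr (4.2 equiv), K2CO3, DMF, 0 °C → rt, argon
Reagents that add atoms: benzyl bromide, BrCc1ccccc1
Why: Williamson etherification of the four phenoxides; K2CO3 is too weak a base to deprotonate the C3 alcohol, so the secondary hydroxyl stays free and C2/C3 are untouched.

Step 2
Reactants: 2 (2R,3S)-5,7,3',4'-tetra-O-benzylcatechin
Product: 3 (2R,3S)-8-bromo-5,7,3',4'-tetra-O-benzylcatechin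
Conditions: NBS (1.0 equiv), CH2Cl2, −78 °C → rt
Reagents that add atoms: N-bromosuccinimide, O=C1CCC(=O)N1Br
Why: Electrophilic aromatic bromination goes to ring A, the ring with three oxygen donors, and in tetra-O-benzyl flavan-3-ols is known to favour C8 over C6 with one equivalent of NBS at low temperature.

Step 3
Reactants: 3 (2R,3S)-8-bromo-5,7,3',4'-tetra-O-benzylcatechin
Product: 4 (2R,3S)-8-bromo-3,5,7,3',4'-penta-O-benzylcatechin
Conditions: NaH, BnBr, DMF, 0 °C → rt
Reagents that add atoms: benzyl bromide, BrCc1ccccc1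
Why: Williamson etherification of the C3 alkoxide, which keeps the C3 configuration because no bond to the stereocentre is broken.

Step 4
Reactants: 5 3,4-bis(benzyloxy)benzaldehyde
Product: 6 4,5-bis(benzyloxy)-2-bromobenzaldehyde
Conditions: Br2, NaOAc, AcOH, rt
Reagents that add atoms: bromine, BrBr
Why: Electrophilic aromatic bromination goes para to the 3-benzyloxy group (C6 of the aldehyde), as is usual for 3,4-dialkoxybenzaldehydes; NaOAc buffers the HBr so the benzyl ethers survive.

Step 5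
Reactants: 6 4,5-bis(benzyloxy)-2-bromobenzaldehyde
Product: 7 ethyl (E)-3-[4,5-bis(benzyloxy)-2-bromophenyl]prop-2-enoate
Conditions: Ph3P=CHCO2Et, toluene, 80 °C
Reagents that add atoms: ethyl (triphenylphosphoranylidene)acetate, CCOC(=O)C=P(c1ccccc1)(c1ccccc1)c1ccccc1
Why: Wittig olefination with a stabilized ylide should give the (E)-enoate selectively and tolerates the aryl bromide.

Step 6
Reactants: 7 ethyl (E)-3-[4,5-bis(benzyloxy)-2-bromophenyl]prop-2-enoate
Product: 8 ethyl (E)-3-[4,5-bis(benzyloxy)-2-(4,4,5,5-tetramethyl-1,3,2-dioxaborolan-2-yl)phenyl]prop-2-enoate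
Conditions: B2pin2, Pd(dppf)Cl2 (3 mol%), KOAc, 1,4-dioxane, 85 °C
Reagents that add atoms: bis(pinacolato)diboron, CC1(C)OB(OC1(C)C)B1OC(C)(C)C(C)(C)O1
Why: Miyaura borylation; the weak acetate base suppresses homocoupling, and an ortho-alkenyl boronate is less prone to protodeboronation than an ortho-formyl one, which is why the enoate is installed before the boron.

Step 7
Reactants: 4 (2R,3S)-8-bromo-3,5,7,3',4'-penta-O-benzylcatechin; 8 ethyl (E)-3-[4,5-bis(benzyloxy)-2-(4,4,5,5-tetramethyl-1,3,2-dioxaborolan-2-yl)phenyl]prop-2-enoate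
Product: 9 ethyl (E)-3-[4,5-bis(benzyloxy)-2-(penta-O-benzylcatechin-8-yl)phenyl]prop-2-enoate
Conditions: Pd(OAc)2 (5 mol%), SPhos (2-dicyclohexylphosphino-2',6'-dimethoxybiphenyl, 10 mol%), K3PO4, toluene/H2O (10:1), 90 °C
Reagents that add atoms: none
Why: Suzuki–Miyaura coupling; the bulky electron-rich biaryl phosphine is the ligand class suited to di-ortho-oxygenated aryl bromides and tri-ortho-substituted biaryls, and the C6'–C8 bond forms without touching any stereocentre.

Step 8
Reactants: 9 ethyl (E)-3-[4,5-bis(benzyloxy)-2-(penta-O-benzylcatechin-8-yl)phenyl]prop-2-enoate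
Product: 10 (E)-3-[4,5-bis(benzyloxy)-2-(penta-O-benzylcatechin-8-yl)phenyl]prop-2-en-1-ol
Conditions: iBu2AlH (2.5 equiv), CH2Cl2, −78 → 0 °C; aq. potassium sodium tartrate (KNaC4H4O6)
Reagents that add atoms: none
Why: 1,2-Reduction of the enoate by the aluminium hydride gives the allylic alcohol with the (E)-alkene and all benzyl ethers intact.

Step 9
Reactants: 10 (E)-3-[4,5-bis(benzyloxy)-2-(penta-O-benzylcatechin-8-yl)phenyl]prop-2-en-1-ol
Product: 11 (E)-3-[4,5-bis(benzyloxy)-2-(penta-O-benzylcatechin-8-yl)phenyl]prop-2-en-1-yl methyl carbonate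
Conditions: ClCO2Me, pyridine, CH2Cl2, 0 °C
Reagents that add atoms: methyl chloroformate, COC(=O)Cl
Why: O-Acylation of the primary allylic alcohol under buffered conditions gives the linear carbonate needed for iridium-catalysed substitution; it is used promptly because the electron-rich cinnamyl system ionizes easily.

Step 10
Reactants: 12 2,4,6-trihydroxybenzaldehyde
Product: 13 2,4-bis(benzyloxy)-6-hydroxybenzaldehyde
Conditions: BnBr (2.05 equiv), K2CO3 (2.2 equiv), DMF, rt
Reagents that add atoms: benzyl bromide, BrCc1ccccc1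
Why: Williamson etherification should stop after two benzylations because the remaining ortho hydroxyl is hydrogen-bonded to the formyl group and is the least nucleophilic.

Step 11
Reactants: 11 (E)-3-[4,5-bis(benzyloxy)-2-(penta-O-benzylcatechin-8-yl)phenyl]prop-2-en-1-yl methyl carbonate; 13 2,4-bis(benzyloxy)-6-hydroxybenzaldehyde
Product: 15 2,4-bis(benzyloxy)-6-{(1S)-1-[4,5-bis(benzyloxy)-2-(penta-O-benzylcatechin-8-yl)phenyl]prop-2-en-1-yloxy}benzaldehyde, via lithium aryloxide 14 (not isolated)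
Conditions: 13 (1.5 equiv), LiN(SiMe3)2 (1.5 equiv), THF, 0 °C; then 11, [Ir(cod)Cl]2 (2 mol%), (Sa,S,S)-(1,1'-binaphthalene-2,2'-diyl) N,N-bis[1-(2-methoxyphenyl)ethyl]phosphoramidite (4 mol%; catalyst pre-activated with n-PrNH2, volatiles removed), THF, rt → 40 °C
Reagents that add atoms: none
Why: Iridium-catalysed asymmetric allylic etherification: ionization of the carbonate gives an allyl–iridium complex that the aryloxide attacks at the aryl-bearing terminus, so the branched ether forms and the new centre (S, the future C2) is set by the cyclometalated chiral phosphoramidite catalyst, whose 2-methoxyphenyl variant is the one suited to ortho-substituted cinnamyl carbonates.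

Step 12
Reactants: 15 2,4-bis(benzyloxy)-6-{(1S)-1-[4,5-bis(benzyloxy)-2-(penta-O-benzylcatechin-8-yl)phenyl]prop-2-en-1-yloxy}benzaldehyde
Product: 16 1,5-bis(benzyloxy)-3-{(1S)-1-[4,5-bis(benzyloxy)-2-(penta-O-benzylcatechin-8-yl)phenyl]prop-2-en-1-yloxy}-2-vinylbenzene
Conditions: Ph3PCH3Br (1.5 equiv), KOtBu (1.4 equiv), THF, 0 °C; then 15, 0 °C → rt
Reagents that add atoms: methyltriphenylphosphonium bromide, C[P+](c1ccccc1)(c1ccccc1)c1ccccc1.[Br-]
Why: Wittig methylenation of the aryl aldehyde with the non-stabilized ylide, kept free of excess base so that the allylic ether centre is neither deprotonated nor isomerized.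

Step 13
Reactants: 16 1,5-bis(benzyloxy)-3-{(1S)-1-[4,5-bis(benzyloxy)-2-(penta-O-benzylcatechin-8-yl)phenyl]prop-2-en-1-yloxy}-2-vinylbenzene
Product: 17 (2S)-5,7-bis(benzyloxy)-2-[4,5-bis(benzyloxy)-2-(penta-O-benzylcatechin-8-yl)phenyl]-2H-chromene
Conditions: second-generation Grubbs catalyst, (H2IMes)(PCy3)Cl2Ru=CHPh (5 mol%), 1,4-benzoquinone (10 mol%), CH2Cl2 (0.005 M), 40 °C, argon, dark
Reagents that add atoms: none
Why: The ruthenium benzylidene should load onto one of the two terminal alkenes, and the resulting alkylidene then engages the other through a ruthenacyclobutane whose cycloreversion expels ethylene and forms the C3=C4 double bond. The closest known reaction type is ring-closing metathesis of 2-vinylphenyl allyl ethers to 2H-chromenes. The pyran ring (ring C of the upper flavan) closes as a six-membered ring by joining the two alkene carbons held ortho to each other on ring A through the ether oxygen, so the ring alkene can only be cis. No stereocentre is created, and C2 (S), set in step 11, is not touched because only alkene carbons take part. The step needs ring closure to outrun cross-metathesis and ruthenium-hydride migration of either double bond, which would destroy the C2 centre; high dilution, the ortho arrangement of the two monosubstituted alkenes, the benzoquinone additive and the exclusion of acid and light should secure this.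

Step 14
Reactants: 17 (2S)-5,7-bis(benzyloxy)-2-[4,5-bis(benzyloxy)-2-(penta-O-benzylcatechin-8-yl)phenyl]-2H-chromene
Product: 19 (2R,3S)-5,7-bis(benzyloxy)-2-[4,5-bis(benzyloxy)-2-(penta-O-benzylcatechin-8-yl)phenyl]chroman-3-ol, via C3-alkylborane 18 (not isolated)
Conditions: BH3·THF (3 equiv), THF, 0 °C → rt; then 3 M NaOH, 30% H2O2, 0 °C → rt
Reagents that add atoms: borane–tetrahydrofuran, B.C1CCOC1 (boron, kept only in 18); hydrogen peroxide, OO
Why: Hydroboration–oxidation of a flav-3-ene: boron adds to C3 (away from the benzylic C4 conjugated to ring A) on the face opposite the bulky C2 aryl group, and oxidation with retention gives the 2,3-trans alcohol, so C3 (S) is set by substrate control from C2.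

Step 15
Reactants: 19 (2R,3S)-5,7-bis(benzyloxy)-2-[4,5-bis(benzyloxy)-2-(penta-O-benzylcatechin-8-yl)phenyl]chroman-3-ol
Product: 20 CNP0353739.1, the C6'–C8-linked catechin dimer
Conditions: H2 (1 atm), Pd(OH)2/C, THF/MeOH/H2O, rt, degassed solvents
Reagents that add atoms: none
Why: Catalytic hydrogenolysis cleaves all nine benzyl ethers under neutral conditions that should leave the flavan C2–O bonds, the biaryl and the four stereocentres unchanged.

**Compound list**

1 | (+)-catechin, (2R,3S) | Oc1cc(O)c2c(c1)O[C@H](c1ccc(O)c(O)c1)[C@@H](O)C2 | starting material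
2 | (2R,3S)-5,7,3',4'-tetra-O-benzylcatechin | c5ccccc5COc1cc(OCc5ccccc5)c2c(c1)O[C@H](c1ccc(OCc5ccccc5)c(OCc5ccccc5)c1)[C@@H](O)C2 | intermediate
3 | (2R,3S)-8-bromo-5,7,3',4'-tetra-O-benzylcatechin | c5ccccc5COc1cc(OCc5ccccc5)c2c(c1Br)O[C@H](c1ccc(OCc5ccccc5)c(OCc5ccccc5)c1)[C@@H](O)C2 | intermediate
4 | (2R,3S)-8-bromo-3,5,7,3',4'-penta-O-benzylcatechin | c5ccccc5COc1cc(OCc5ccccc5)c2c(c1Br)O[C@H](c1ccc(OCc5ccccc5)c(OCc5ccccc5)c1)[C@@H](OCc5ccccc5)C2 | intermediate
5 | 3,4-bis(benzyloxy)benzaldehyde | O=Cc1ccc(OCc2ccccc2)c(OCc2ccccc2)c1 | starting material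
6 | 4,5-bis(benzyloxy)-2-bromobenzaldehyde | O=Cc1cc(OCc2ccccc2)c(OCc2ccccc2)cc1Br | intermediate
7 | ethyl (E)-3-[4,5-bis(benzyloxy)-2-bromophenyl]prop-2-enoate | CCOC(=O)/C=C/c1cc(OCc2ccccc2)c(OCc2ccccc2)cc1Br | intermediate
8 | ethyl (E)-3-[4,5-bis(benzyloxy)-2-(pinacolatoboryl)phenyl]prop-2-enoate | CCOC(=O)/C=C/c1cc(OCc2ccccc2)c(OCc2ccccc2)cc1B1OC(C)(C)C(C)(C)O1 | intermediate
9 | ethyl (E)-3-[4,5-bis(benzyloxy)-2-(penta-O-benzylcatechin-8-yl)phenyl]prop-2-enoate | CCOC(=O)/C=C/c1cc(OCc5ccccc5)c(OCc5ccccc5)cc1-c1c(OCc5ccccc5)cc(OCc5ccccc5)c2c1O[C@H](c1ccc(OCc5ccccc5)c(OCc5ccccc5)c1)[C@@H](OCc5ccccc5)C2 | intermediate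
10 | (E)-3-[4,5-bis(benzyloxy)-2-(penta-O-benzylcatechin-8-yl)phenyl]prop-2-en-1-ol | OC/C=C/c1cc(OCc5ccccc5)c(OCc5ccccc5)cc1-c1c(OCc5ccccc5)cc(OCc5ccccc5)c2c1O[C@H](c1ccc(OCc5ccccc5)c(OCc5ccccc5)c1)[C@@H](OCc5ccccc5)C2 | intermediate
11 | (E)-cinnamyl methyl carbonate of 10 | COC(=O)OC/C=C/c1cc(OCc5ccccc5)c(OCc5ccccc5)cc1-c1c(OCc5ccccc5)cc(OCc5ccccc5)c2c1O[C@H](c1ccc(OCc5ccccc5)c(OCc5ccccc5)c1)[C@@H](OCc5ccccc5)C2 | intermediate
12 | 2,4,6-trihydroxybenzaldehyde | O=Cc1c(O)cc(O)cc1O | starting material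
13 | 2,4-bis(benzyloxy)-6-hydroxybenzaldehyde | O=Cc1c(O)cc(OCc5ccccc5)cc1OCc5ccccc5 | intermediate
14 | lithium 3,5-bis(benzyloxy)-2-formylphenolate | [Li+].[O-]c1cc(OCc2ccccc2)cc(OCc2ccccc2)c1C=O | intermediate
15 | (S)-branched allyl aryl ether aldehyde | O=Cc1c(OCc5ccccc5)cc(OCc5ccccc5)cc1O[C@H](c1cc(OCc5ccccc5)c(OCc5ccccc5)cc1-c1c(OCc5ccccc5)cc(OCc5ccccc5)c2c1O[C@H](c1ccc(OCc5ccccc5)c(OCc5ccccc5)c1)[C@@H](OCc5ccccc5)C2)C=C | intermediate
16 | (S)-2-vinylaryl 1-arylallyl ether (metathesis precursor) | C=Cc1c(OCc5ccccc5)cc(OCc5ccccc5)cc1O[C@H](c1cc(OCc5ccccc5)c(OCc5ccccc5)cc1-c1c(OCc5ccccc5)cc(OCc5ccccc5)c2c1O[C@H](c1ccc(OCc5ccccc5)c(OCc5ccccc5)c1)[C@@H](OCc5ccccc5)C2)C=C | intermediate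
17 | (2S)-flav-3-ene linked at C6' to penta-O-benzylcatechin | c5ccccc5COc1cc(OCc5ccccc5)c2c(c1)O[C@H](c1cc(OCc5ccccc5)c(OCc5ccccc5)cc1-c1c(OCc5ccccc5)cc(OCc5ccccc5)c3c1O[C@H](c1ccc(OCc5ccccc5)c(OCc5ccccc5)c1)[C@@H](OCc5ccccc5)C3)C=C2 | intermediate
18 | C3-alkylborane (2,3-trans) | c5ccccc5COc1cc(OCc5ccccc5)c2c(c1)O[C@H](c1cc(OCc5ccccc5)c(OCc5ccccc5)cc1-c1c(OCc5ccccc5)cc(OCc5ccccc5)c3c1O[C@H](c1ccc(OCc5ccccc5)c(OCc5ccccc5)c1)[C@@H](OCc5ccccc5)C3)[C@@H](B)C2 | intermediate
19 | (2R,3S)-flavan-3-ol, nona-O-benzyl ether of the target | c5ccccc5COc1cc(OCc5ccccc5)c2c(c1)O[C@H](c1cc(OCc5ccccc5)c(OCc5ccccc5)cc1-c1c(OCc5ccccc5)cc(OCc5ccccc5)c3c1O[C@H](c1ccc(OCc5ccccc5)c(OCc5ccccc5)c1)[C@@H](OCc5ccccc5)C3)[C@@H](O)C2 | intermediate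
20 | CNP0353739.1 | Oc1cc(O)c2c(c1)O[C@H](c1cc(O)c(O)cc1-c1c(O)cc(O)c3c1O[C@H](c1ccc(O)c(O)c1)[C@@H](O)C3)[C@@H](O)C2 | target

**Step count and risks**

Total steps: 15. Longest linear sequence: 11 steps (steps 1, 2, 3, 7, 8, 9, 11, 12, 13, 14, 15 from (+)-catechin; the branch from 5 through steps 4, 5, 6 is equally long).

Steps most likely to fail:

1. Step 11. Ionization of the carbonate may be slow at the crowded ortho-aryl cinnamyl position. The formyl-substituted aryloxide is a fair leaving group, so the product ether may re-ionize on iridium, leaking to the linear ether and eroding the new centre. Fallback, from 9, rejoining at 15: Lemieux–Johnson cleavage of the enoate alkene of 9 (OsO4 cat., NaIO4, 2,6-lutidine, dioxane/H2O) should give 4,5-bis(benzyloxy)-2-(penta-O-benzylcatechin-8-yl)benzaldehyde F1. Catalytic asymmetric vinylation of F1 with Zn(CH=CH2)2 and a chiral β-amino alcohol ligand such as 3-exo-(dimethylamino)isoborneol (antipode chosen for the R carbinol) should give (1R)-1-[4,5-bis(benzyloxy)-2-(penta-O-benzylcatechin-8-yl)phenyl]prop-2-en-1-ol F2. Mitsunobu etherification of F2 with phenol 13 (PPh3, DIAD, toluene, −20 °C) should then give 15 with inversion; low temperature and a non-polar solvent are chosen to hold back ionization of this electron-rich benzylic alcohol.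

2. Step 13. Initiation may be slow at two congested alkenes, so that oligomerization competes, and ruthenium hydride may isomerize the allyl ether or move the chromene double bond. Fallback, from 10 and 13, rejoining at 17: MnO2 oxidation of 10 should give (E)-3-[4,5-bis(benzyloxy)-2-(penta-O-benzylcatechin-8-yl)phenyl]prop-2-enal F3. Domino oxa-Michael/aldol condensation of F3 with 13 under iminium catalysis by a diarylprolinol silyl ether (antipode chosen for the required C2 configuration; 2-nitrobenzoic acid, toluene, rt) closes the pyran ring and should give (2R)-5,7-bis(benzyloxy)-2-[4,5-bis(benzyloxy)-2-(penta-O-benzylcatechin-8-yl)phenyl]-2H-chromene-3-carbaldehyde F4. Decarbonylation of F4 with stoichiometric RhCl(PPh3)3 (toluene, 90 °C, dark) should then give 17; the temperature is kept as low as possible to avoid thermal ring-opening of the chromene.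

3. Step 7. Oxidative addition of the hindered, electron-rich bromide to zerovalent palladium may be slow, so that protodeboronation of 8 and hydrodebromination of 4 win. Fallback, from 4, rejoining at 9: bromine–lithium exchange on 4 (n-BuLi, THF, −78 °C) should give 8-lithio-penta-O-benzylcatechin F5, and transmetalation with ZnCl2 should give 8-(chlorozincio)-penta-O-benzylcatechin F6. Negishi coupling of F6 with aryl bromide 7 (Pd(OAc)2, SPhos, THF, 50 °C) should give 9; this reverses the polarity, so the easy oxidative addition is now that of the enoate-activated bromide.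

**Further compounds**

F1 | step 11 | 4,5-bis(benzyloxy)-2-(penta-O-benzylcatechin-8-yl)benzaldehyde | O=Cc1cc(OCc5ccccc5)c(OCc5ccccc5)cc1-c1c(OCc5ccccc5)cc(OCc5ccccc5)c2c1O[C@H](c1ccc(OCc5ccccc5)c(OCc5ccccc5)c1)[C@@H](OCc5ccccc5)C2
F2 | step 11 | (1R)-1-[4,5-bis(benzyloxy)-2-(penta-O-benzylcatechin-8-yl)phenyl]prop-2-en-1-ol | O[C@@H](c1cc(OCc5ccccc5)c(OCc5ccccc5)cc1-c1c(OCc5ccccc5)cc(OCc5ccccc5)c2c1O[C@H](c1ccc(OCc5ccccc5)c(OCc5ccccc5)c1)[C@@H](OCc5ccccc5)C2)C=C
F3 | step 13 | (E)-3-[4,5-bis(benzyloxy)-2-(penta-O-benzylcatechin-8-yl)phenyl]prop-2-enal | O=C/C=C/c1cc(OCc5ccccc5)c(OCc5ccccc5)cc1-c1c(OCc5ccccc5)cc(OCc5ccccc5)c2c1O[C@H](c1ccc(OCc5ccccc5)c(OCc5ccccc5)c1)[C@@H](OCc5ccccc5)C2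
F4 | step 13 | (2R)-5,7-bis(benzyloxy)-2-[4,5-bis(benzyloxy)-2-(penta-O-benzylcatechin-8-yl)phenyl]-2H-chromene-3-carbaldehyde | c5ccccc5COc1cc(OCc5ccccc5)c2c(c1)O[C@H](c1cc(OCc5ccccc5)c(OCc5ccccc5)cc1-c1c(OCc5ccccc5)cc(OCc5ccccc5)c3c1O[C@H](c1ccc(OCc5ccccc5)c(OCc5ccccc5)c1)[C@@H](OCc5ccccc5)C3)C(C=O)=C2
F5 | step 7 | 8-lithio-penta-O-benzylcatechin | [Li]c1c(OCc5ccccc5)cc(OCc5ccccc5)c2c1O[C@H](c1ccc(OCc5ccccc5)c(OCc5ccccc5)c1)[C@@H](OCc5ccccc5)C2
F6 | step 7 | 8-(chlorozincio)-penta-O-benzylcatechin | Cl[Zn]c1c(OCc5ccccc5)cc(OCc5ccccc5)c2c1O[C@H](c1ccc(OCc5ccccc5)c(OCc5ccccc5)c1)[C@@H](OCc5ccccc5)C2
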